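**Plan** (flavanone numbering: O1, C2, C3, C4, C4a, C5–C8, C8a)

1. Retrosynthesis first removes the two silyl ethers, then cuts ring A at C5–C6, C7–C8 and C4a–C5, leading back to a vinylketene (from diazo ketone 15) and the prenyl siloxyalkyne 20.
2. This cut is available because ring A is a resorcinol with oxygen on C5 and C7, the prenyl group on C6 between them, hydrogen on C8, and fusion to ring C through C4a and C8a, which is the pattern a ketene–ynol ether benzannulation produces.
3. Further cuts: the diazo carbon (C8) back to an acetyl methyl group (13); O1–C8a and C4a–C8a back to methyl ketone 8 and ester 9; C2–C3 back to aldehyde 4; the aryl–prenyl bond back to 4-hydroxybenzaldehyde.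
4. Forward: ring B is bought, ring C is built on it as a 6-acyl-2,3-dihydropyran-4-one (steps 1–8), ring A is annulated onto ring C (step 11), and both silyl groups are removed in step 12; the alkyne arm is steps 9–10.
5. Stereochemistry: the only stereocentre, C2 (S), is set by reagent-controlled allylboration of 4 (step 3), and no later step breaks a bond to it.

Key step: step 11

Remark: the B-allyldiisopinocampheylborane of the (+)-α-pinene series is assumed to add to the Si face of aryl aldehydes (giving the S carbinol), and 9 and 16 are assumed to be purchasable.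

**Step 1**
Reactants: 1 4-hydroxybenzaldehyde; 2 prenyl bromide (1-bromo-3-methylbut-2-ene)
Product: 3 4-hydroxy-3-(3-methylbut-2-enyl)benzaldehyde
Conditions: KOH (10% aq.), 25 °C
Reagents that add atoms: none
Why: In water the phenoxide oxygen is tied up by hydrogen bonding, so the soft allylic bromide alkylates the ortho carbon (C-alkylation of an ambident phenoxide), and the formyl group deactivates the ring against a second prenylation.

**Step 2**
Reactants: 3 4-hydroxy-3-(3-methylbut-2-enyl)benzaldehyde
Product: 4 3-(3-methylbut-2-enyl)-4-(triisopropylsilyloxy)benzaldehyde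
Conditions: iPr3SiOTf, 2,6-lutidine, CH2Cl2, 0 °C
Reagents that add atoms: triisopropylsilyl trifluoromethanesulfonate, CC(C)[Si](OS(=O)(=O)C(F)(F)F)(C(C)C)C(C)C
Why: A silyl triflate with a hindered pyridine base silylates even this ortho-substituted phenol (silyl ether formation), and the bulky triisopropylsilyl ether is chosen because it should survive the amide bases, aqueous acid and light of steps 3–11 yet leave with fluoride at the end.

**Step 3**
Reactants: 4 3-(3-methylbut-2-enyl)-4-(triisopropylsilyloxy)benzaldehyde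
Product: 6 (1S)-1-[3-(3-methylbut-2-enyl)-4-(triisopropylsilyloxy)phenyl]but-3-en-1-ol, via borinate ester 5 (not isolated)
Conditions: Ipc2B(allyl) [Ipc = isopinocampheyl, (+)-α-pinene series], Et2O, −78 °C; then NaBO3·4H2O, THF/H2O, 25 °C
Reagents that add atoms: B-allyldiisopinocampheylborane of the (+)-α-pinene series, C=CCB([C@@H]1C[C@@H]2C[C@@H](C2(C)C)[C@H]1C)[C@@H]1C[C@@H]2C[C@@H](C2(C)C)[C@H]1C
Why: Brown allylboration runs through a chair six-membered transition state in which the isopinocampheyl groups steer the allyl group to the Si face of the aldehyde, which should set the (S) carbinol centre (the future C2), and perborate then frees the alcohol from borinate 5 without harming the aryl silyl ether.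

**Step 4**
Reactants: 6 (1S)-1-[3-(3-methylbut-2-enyl)-4-(triisopropylsilyloxy)phenyl]but-3-en-1-ol
Product: 7 tert-butyldimethylsilyl ether of 6
Conditions: t-BuMe2SiCl, imidazole, DMF, 25 °C
Reagents that add atoms: tert-butyldimethylsilyl chloride, CC(C)(C)[Si](C)(C)Cl
Why: Imidazole-promoted silylation of the secondary benzylic alcohol masks the hydroxyl so that the aldol-type centre cannot undergo retro-aldol cleavage or elimination under the base of step 6.

**Step 5**
Reactants: 7 tert-butyldimethylsilyl ether of 6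
Product: 8 (4S)-4-(tert-butyldimethylsilyloxy)-4-[3-(3-methylbut-2-enyl)-4-(triisopropylsilyloxy)phenyl]butan-2-one
Conditions: PdCl2 (cat.), CuCl (cat.), O2 (1 atm), DMF/H2O 7:1, 25 °C
Reagents that add atoms: water, O
Why: In this Tsuji–Wacker oxidation divalent palladium binds only the monosubstituted alkene, water attacks its internal carbon (Markovnikov) to give the methyl ketone with O2 as terminal oxidant, and the trisubstituted prenyl alkene is too hindered to compete.

**Step 6**
Reactants: 8 (4S)-4-(tert-butyldimethylsilyloxy)-4-[3-(3-methylbut-2-enyl)-4-(triisopropylsilyloxy)phenyl]butan-2-one; 9 methyl 2,2-dimethoxypropanoate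
Product: 10 (7S)-7-(tert-butyldimethylsilyloxy)-2,2-dimethoxy-7-[3-(3-methylbut-2-enyl)-4-(triisopropylsilyloxy)phenyl]heptane-3,5-dione
Conditions: LiN(SiMe3)2 (2.2 equiv), THF, −78 °C; then 9, −78 → −20 °C; AcOH quench
Reagents that add atoms: none
Why: In this crossed Claisen condensation the amide base removes a methyl proton under kinetic control, the enolate acylates the non-enolisable, inductively activated α,α-dialkoxy ester 9, and the second equivalent of base holds the β-diketone as its enolate so that the acylation runs to completion.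

**Step 7**
Reactants: 10 (7S)-7-(tert-butyldimethylsilyloxy)-2,2-dimethoxy-7-[3-(3-methylbut-2-enyl)-4-(triisopropylsilyloxy)phenyl]heptane-3,5-dione
Product: 13 (2S)-6-acetyl-2-[3-(3-methylbut-2-enyl)-4-(triisopropylsilyloxy)phenyl]-2,3-dihydropyran-4-one, via hydroxy diketone 11 (not isolated), via ketal pyranone 12 (not isolated)
Conditions: HCl (2 M aq.), THF, 0 → 25 °C
Reagents that add atoms: water, O
Why: This is the acid-mediated cyclodehydration of a δ-hydroxy β-diketone: once the benzylic silyl ether is hydrolysed, the hydroxyl of 11 adds to the ketone next to the ketal carbon (6-exo-trig hemiketalisation) and water is lost to give vinylogous ester 12, whose deactivated ketal is expected to hydrolyse last, and because the benzylic C–O bond is never broken the (S) centre is kept.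

**Step 8**
Reactants: 13 (2S)-6-acetyl-2-[3-(3-methylbut-2-enyl)-4-(triisopropylsilyloxy)phenyl]-2,3-dihydropyran-4-one
Product: 15 (2S)-6-(2-diazoacetyl)-2-[3-(3-methylbut-2-enyl)-4-(triisopropylsilyloxy)phenyl]-2,3-dihydropyran-4-one, via trifluoroacetyl diketone 14 (not isolated)
Conditions: LiN(SiMe3)2, THF, −78 °C; CF3CO2CH2CF3; HCl (1 M aq.) work-up; then MeSO2N3, Et3N, H2O (1 equiv), MeCN, 25 °C
Reagents that add atoms: methanesulfonyl azide, CS(=O)(=O)N=[N+]=[N-]; 2,2,2-trifluoroethyl trifluoroacetate, O=C(OCC(F)(F)F)C(F)(F)F (its atoms stay only in 14)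
Why: In this detrifluoroacetylative (Regitz-type deacylative) diazo transfer the acetyl methyl group, the most acidic and least hindered α-position (the C3 methylene belongs to a vinylogous ester), should be enolised and trifluoroacetylated to 14, which takes the diazo group from the sulfonyl azide and sheds the trifluoroacetyl group as the sulfonamide, so the ene-dione is never exposed to diazomethane.

**Step 9**
Reactants: 16 4-methylpent-3-enoic acid
Product: 17 methyl 4-methylpent-3-enoate
Conditions: MeI, K2CO3, DMF, 25 °C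
Reagents that add atoms: iodomethane, CI
Why: SN2 alkylation of the carboxylate gives the methyl ester without acid, to which this β,γ-unsaturated acid would respond by lactonisation.

**Step 10**
Reactants: 17 methyl 4-methylpent-3-enoate
Product: 20 triisopropyl(5-methylhex-4-en-1-ynyloxy)silane, via dibromo enolate 18 (not isolated), via lithium ynolate 19 (not isolated)
Conditions: CH2Br2, lithium 2,2,6,6-tetramethylpiperidide, THF, −78 °C; 17; LiN(SiMe3)2; n-BuLi, −78 → 25 °C; then iPr3SiCl, −78 → 25 °C
Reagents that add atoms: dibromomethane, BrCBr; chlorotriisopropylsilane, CC(C)[Si](Cl)(C(C)C)C(C)C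
Why: In this Kowalski ynolate synthesis dibromomethyllithium adds to the ester, dibromo ketone enolate 18 undergoes bromine–lithium exchange and 1,2-shift of the prenyl group to give ynolate 19, and the bulky silyl chloride traps 19 on oxygen.

**Step 11**
Reactants: 15 (2S)-6-(2-diazoacetyl)-2-[3-(3-methylbut-2-enyl)-4-(triisopropylsilyloxy)phenyl]-2,3-dihydropyran-4-one; 20 triisopropyl(5-methylhex-4-en-1-ynyloxy)silane (1.5 equiv)
Product: 25 (2S)-5-hydroxy-6-(3-methylbut-2-enyl)-2-[3-(3-methylbut-2-enyl)-4-(triisopropylsilyloxy)phenyl]-7-(triisopropylsilyloxy)chroman-4-one, via vinylketene 21 (not isolated), via vinylcyclobutenone 22 (not isolated), via dienylketene 23 (not isolated), via cyclohexadienone 24 (not isolated)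
Conditions: hν (medium-pressure Hg lamp, Pyrex filter), ClCH2CH2Cl, 25 °C; then 80 °C
Reagents that add atoms: none
Why: Light expels N2 from 15 and the Wolff shift moves pyranone carbon C6 (the future C8a) onto the diazo carbon (the future C8), giving vinylketene 21 whose ketene carbon (the future C5) is conjugated with the ring C double bond C8a=C4a. The polarised siloxyalkyne 20 adds across the ketene C=C bond in a [2+2] cycloaddition that forms C5–C6 and C7–C8 and closes the transient four-membered ring of 22, which opens by a 4π electrocyclic step (thermal or light-driven) to dienylketene 23. Ring A then closes by thermal disrotatory 6π electrocyclisation between C5 and C4a, and cyclohexadienone 24 tautomerises to the phenol, held by a hydrogen bond to the C4 carbonyl. The closest known reaction is the Danheiser benzannulation in its photochemical diazo ketone form with siloxyalkynes, which delivers resorcinol monosilyl ethers. No stereocentre is formed, since the sp3 carbons of 22 and 24 vanish on aromatisation, and C2, insulated by the C3 methylene, is only a spectator. The step needs regio- and chemoselectivity: the nucleophilic prenyl-bearing alkyne carbon attacks the ketene carbonyl carbon, which fixes 5-OH, 6-prenyl, 7-silyloxy and 8-H and excludes the 8-prenyl isomer, and the electron-rich ynol ether, used in excess, should outrun the two trisubstituted prenyl alkenes as ketene trap.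

**Step 12**
Reactants: 25 (2S)-5-hydroxy-6-(3-methylbut-2-enyl)-2-[3-(3-methylbut-2-enyl)-4-(triisopropylsilyloxy)phenyl]-7-(triisopropylsilyloxy)chroman-4-one
Product: 26 (2S)-5,7-dihydroxy-2-[4-hydroxy-3-(3-methylbut-2-enyl)phenyl]-6-(3-methylbut-2-enyl)chroman-4-one
Conditions: Bu4NF, AcOH, THF, 0 °C
Reagents that add atoms: none
Why: Fluoride cleaves both aryl silicon–oxygen bonds (desilylation), and the acetic acid buffer keeps the medium from becoming basic enough to open the flavanone to its chalcone, so C2 should not racemise and the ortho-prenylphenols never meet strong acid.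

**Compound list**

1 | 4-hydroxybenzaldehyde | O=Cc1ccc(O)cc1 | starting material
2 | prenyl bromide | CC(C)=CCBr | starting material
3 | 4-hydroxy-3-(3-methylbut-2-enyl)benzaldehyde | O=Cc1ccc(O)c(CC=C(C)C)c1 | intermediate
4 | 3-(3-methylbut-2-enyl)-4-(triisopropylsilyloxy)benzaldehyde | O=Cc1ccc(O[Si](C(C)C)(C(C)C)C(C)C)c(CC=C(C)C)c1 | intermediate
5 | (1S)-1-[3-(3-methylbut-2-enyl)-4-(triisopropylsilyloxy)phenyl]but-3-enyl diisopinocampheylborinate | C=CC[C@H](OB([C@@H]1C[C@@H]2C[C@@H](C2(C)C)[C@H]1C)[C@@H]1C[C@@H]2C[C@@H](C2(C)C)[C@H]1C)c1ccc(O[Si](C(C)C)(C(C)C)C(C)C)c(CC=C(C)C)c1 | intermediate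
6 | (1S)-1-[3-(3-methylbut-2-enyl)-4-(triisopropylsilyloxy)phenyl]but-3-en-1-ol | C=CC[C@H](O)c1ccc(O[Si](C(C)C)(C(C)C)C(C)C)c(CC=C(C)C)c1 | intermediate
7 | tert-butyldimethylsilyl ether of 6 | C=CC[C@H](O[Si](C)(C)C(C)(C)C)c1ccc(O[Si](C(C)C)(C(C)C)C(C)C)c(CC=C(C)C)c1 | intermediate
8 | (4S)-4-(tert-butyldimethylsilyloxy)-4-[3-(3-methylbut-2-enyl)-4-(triisopropylsilyloxy)phenyl]butan-2-one | CC(=O)C[C@H](O[Si](C)(C)C(C)(C)C)c1ccc(O[Si](C(C)C)(C(C)C)C(C)C)c(CC=C(C)C)c1 | intermediate
9 | methyl 2,2-dimethoxypropanoate | COC(=O)C(C)(OC)OC | starting material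
10 | (7S)-7-(tert-butyldimethylsilyloxy)-2,2-dimethoxy-7-[3-(3-methylbut-2-enyl)-4-(triisopropylsilyloxy)phenyl]heptane-3,5-dione | CC(OC)(OC)C(=O)CC(=O)C[C@H](O[Si](C)(C)C(C)(C)C)c1ccc(O[Si](C(C)C)(C(C)C)C(C)C)c(CC=C(C)C)c1 | intermediate
11 | (7S)-7-hydroxy-2,2-dimethoxy-7-[3-(3-methylbut-2-enyl)-4-(triisopropylsilyloxy)phenyl]heptane-3,5-dione | CC(OC)(OC)C(=O)CC(=O)C[C@H](O)c1ccc(O[Si](C(C)C)(C(C)C)C(C)C)c(CC=C(C)C)c1 | intermediate
12 | (2S)-6-(1,1-dimethoxyethyl)-2-[3-(3-methylbut-2-enyl)-4-(triisopropylsilyloxy)phenyl]-2,3-dihydropyran-4-one | CC(OC)(OC)C1=CC(=O)C[C@@H](c2ccc(O[Si](C(C)C)(C(C)C)C(C)C)c(CC=C(C)C)c2)O1 | intermediate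
13 | (2S)-6-acetyl-2-[3-(3-methylbut-2-enyl)-4-(triisopropylsilyloxy)phenyl]-2,3-dihydropyran-4-one | CC(=O)C1=CC(=O)C[C@@H](c2ccc(O[Si](C(C)C)(C(C)C)C(C)C)c(CC=C(C)C)c2)O1 | intermediate
14 | (2S)-2-[3-(3-methylbut-2-enyl)-4-(triisopropylsilyloxy)phenyl]-6-(4,4,4-trifluoro-3-oxobutanoyl)-2,3-dihydropyran-4-one | O=C(CC(=O)C(F)(F)F)C1=CC(=O)C[C@@H](c2ccc(O[Si](C(C)C)(C(C)C)C(C)C)c(CC=C(C)C)c2)O1 | intermediate
15 | (2S)-6-(2-diazoacetyl)-2-[3-(3-methylbut-2-enyl)-4-(triisopropylsilyloxy)phenyl]-2,3-dihydropyran-4-one | [N-]=[N+]=CC(=O)C1=CC(=O)C[C@@H](c2ccc(O[Si](C(C)C)(C(C)C)C(C)C)c(CC=C(C)C)c2)O1 | intermediate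
16 | 4-methylpent-3-enoic acid | CC(C)=CCC(=O)O | starting material
17 | methyl 4-methylpent-3-enoate | COC(=O)CC=C(C)C | intermediate
18 | lithium 1,1-dibromo-5-methylhexa-1,4-dien-2-olate | [Li]OC(CC=C(C)C)=C(Br)Br | intermediate
19 | lithium 5-methylhex-4-en-1-yn-1-olate | [Li]OC#CCC=C(C)C | intermediate
20 | triisopropyl(5-methylhex-4-en-1-ynyloxy)silane | CC(C)=CCC#CO[Si](C(C)C)(C(C)C)C(C)C | intermediate
21 | (2S)-2-[3-(3-methylbut-2-enyl)-4-(triisopropylsilyloxy)phenyl]-6-(2-oxoethenyl)-2,3-dihydropyran-4-one (vinylketene) | O=C=CC1=CC(=O)C[C@@H](c2ccc(O[Si](C(C)C)(C(C)C)C(C)C)c(CC=C(C)C)c2)O1 | intermediate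
22 | 2-(3-methylbut-2-enyl)-4-[(2S)-2-[3-(3-methylbut-2-enyl)-4-(triisopropylsilyloxy)phenyl]-4-oxo-2,3-dihydropyran-6-yl]-3-(triisopropylsilyloxy)cyclobut-2-en-1-one (both epimers at the ring carbon) | O=C1C(CC=C(C)C)=C(O[Si](C(C)C)(C(C)C)C(C)C)C1C2=CC(=O)C[C@@H](c3ccc(O[Si](C(C)C)(C(C)C)C(C)C)c(CC=C(C)C)c3)O2 | intermediate
23 | (2S)-6-[5-methyl-2-(oxomethylidene)-3-(triisopropylsilyloxy)... dienylketene: O=C=C(prenyl)–C(OSi-iPr3)=CH– attached to C6 of the dihydropyranone | O=C=C(CC=C(C)C)C(O[Si](C(C)C)(C(C)C)C(C)C)=CC1=CC(=O)C[C@@H](c2ccc(O[Si](C(C)C)(C(C)C)C(C)C)c(CC=C(C)C)c2)O1 | intermediate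
24 | (2S)-6-(3-methylbut-2-enyl)-2-[3-(3-methylbut-2-enyl)-4-(triisopropylsilyloxy)phenyl]-7-(triisopropylsilyloxy)-2,3-dihydro-4aH-chromene-4,5-dione (both epimers at C4a) | O=C1C(CC=C(C)C)=C(O[Si](C(C)C)(C(C)C)C(C)C)C=C2O[C@H](c3ccc(O[Si](C(C)C)(C(C)C)C(C)C)c(CC=C(C)C)c3)CC(=O)C21 | intermediate
25 | (2S)-5-hydroxy-6-(3-methylbut-2-enyl)-2-[3-(3-methylbut-2-enyl)-4-(triisopropylsilyloxy)phenyl]-7-(triisopropylsilyloxy)chroman-4-one | CC(C)=CCc1cc([C@@H]2CC(=O)c3c(cc(O[Si](C(C)C)(C(C)C)C(C)C)c(CC=C(C)C)c3O)O2)ccc1O[Si](C(C)C)(C(C)C)C(C)C | intermediate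
26 | (2S)-5,7-dihydroxy-2-[4-hydroxy-3-(3-methylbut-2-enyl)phenyl]-6-(3-methylbut-2-enyl)chroman-4-one | CC(C)=CCc1cc([C@@H]2CC(=O)c3c(cc(O)c(CC=C(C)C)c3O)O2)ccc1O | target

**Totals and risks**

Total step count: 12. Longest linear sequence: 10 steps (steps 1–8, 11 and 12, from 1); the alkyne arm adds steps 9 and 10.

The three steps most likely to fail:

Step 11. What may go wrong: the light needed for the Wolff rearrangement also excites the ene-dione of 15 and the ketones formed after it, so cycloaddition to the prenyl alkenes or to the ynol ether, or incomplete opening of the cyclobutenone, may consume material before ring A closes. The fallback sets out from 15 and returns at 25, making the same vinylketene in the dark. Silver-promoted Wolff rearrangement of 15 in wet THF (PhCO2Ag cat., monovalent silver, Et3N, THF/H2O, 25 °C) should give 2-[(2S)-2-[3-(3-methylbut-2-enyl)-4-(triisopropylsilyloxy)phenyl]-4-oxo-2,3-dihydropyran-6-yl]acetic acid F1, which is kept cold because it is a vinylogous β-keto acid. Oxalyl chloride with a trace of DMF in CH2Cl2 at 0 °C should convert it into 2-[(2S)-2-[3-(3-methylbut-2-enyl)-4-(triisopropylsilyloxy)phenyl]-4-oxo-2,3-dihydropyran-6-yl]acetyl chloride F2. Slow addition of Et3N to F2 and 20 in toluene at 25 °C, then heating to 80 °C, should release 21 by dehydrochlorination and carry it through 22, 23 and 24 to 25.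

Step 8. What may go wrong: deprotonation at C3 of the pyranone instead of the acetyl methyl group, leading to trifluoroacetylation and diazo transfer at the wrong carbon, or to β-elimination of the ring oxygen with loss of configuration at C2. The fallback sets out from 8 and returns at 15, replacing diazo transfer by acylation of diazomethane. Claisen condensation of 8 with dimethyl oxalate (LiN(SiMe3)2, THF, −78 °C) should give methyl (6S)-6-(tert-butyldimethylsilyloxy)-6-[3-(3-methylbut-2-enyl)-4-(triisopropylsilyloxy)phenyl]-2,4-dioxohexanoate F3. Aqueous HCl in THF should close it to methyl (2S)-2-[3-(3-methylbut-2-enyl)-4-(triisopropylsilyloxy)phenyl]-4-oxo-2,3-dihydropyran-6-carboxylate F4. Me3SnOH in ClCH2CH2Cl at 70 °C should hydrolyse the ester under neutral conditions to (2S)-2-[3-(3-methylbut-2-enyl)-4-(triisopropylsilyloxy)phenyl]-4-oxo-2,3-dihydropyran-6-carboxylic acid F5. Isobutyl chloroformate and N-methylmorpholine in THF at −15 °C should give the isobutyl carbonic mixed anhydride of that acid F6, and CH2N2 in Et2O at 0 °C should then give 15. A small excess and short contact time are used to limit dipolar addition of diazomethane to the ring alkene.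

Step 10. What may go wrong: proton abstraction from the doubly activated methylene of the β,γ-unsaturated ester or of the intermediates by the carbenoid and the alkyllithium, in place of carbonyl addition and bromine–lithium exchange, so that little ynolate forms. The fallback sets out from 2 and returns at 20 through 19, making the ynolate by oxidation of an acetylide. Copper-catalysed coupling of 2 with HC≡CMgBr (CuBr cat., THF, 0 → 25 °C) should give 5-methylhex-4-en-1-yne F7 by attack at the unsubstituted allylic terminus. n-BuLi in THF at −78 °C should give lithium 5-methylhex-4-en-1-ynide F8, which is oxidised by t-BuOOLi (from t-BuOOH and LiN(SiMe3)2, −78 → 0 °C) to ynolate 19, and iPr3SiOTf at −78 °C should then give 20.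

**Further compounds**

F1 | step 11 | 2-[(2S)-2-[3-(3-methylbut-2-enyl)-4-(triisopropylsilyloxy)phenyl]-4-oxo-2,3-dihydropyran-6-yl]acetic acid | OC(=O)CC1=CC(=O)C[C@@H](c2ccc(O[Si](C(C)C)(C(C)C)C(C)C)c(CC=C(C)C)c2)O1
F2 | step 11 | 2-[(2S)-2-[3-(3-methylbut-2-enyl)-4-(triisopropylsilyloxy)phenyl]-4-oxo-2,3-dihydropyran-6-yl]acetyl chloride | ClC(=O)CC1=CC(=O)C[C@@H](c2ccc(O[Si](C(C)C)(C(C)C)C(C)C)c(CC=C(C)C)c2)O1
F3 | step 8 | methyl (6S)-6-(tert-butyldimethylsilyloxy)-6-[3-(3-methylbut-2-enyl)-4-(triisopropylsilyloxy)phenyl]-2,4-dioxohexanoate | COC(=O)C(=O)CC(=O)C[C@H](O[Si](C)(C)C(C)(C)C)c1ccc(O[Si](C(C)C)(C(C)C)C(C)C)c(CC=C(C)C)c1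
F4 | step 8 | methyl (2S)-2-[3-(3-methylbut-2-enyl)-4-(triisopropylsilyloxy)phenyl]-4-oxo-2,3-dihydropyran-6-carboxylate | COC(=O)C1=CC(=O)C[C@@H](c2ccc(O[Si](C(C)C)(C(C)C)C(C)C)c(CC=C(C)C)c2)O1
F5 | step 8 | (2S)-2-[3-(3-methylbut-2-enyl)-4-(triisopropylsilyloxy)phenyl]-4-oxo-2,3-dihydropyran-6-carboxylic acid | OC(=O)C1=CC(=O)C[C@@H](c2ccc(O[Si](C(C)C)(C(C)C)C(C)C)c(CC=C(C)C)c2)O1
F6 | step 8 | isobutyl carbonic anhydride of F5 | CC(C)COC(=O)OC(=O)C1=CC(=O)C[C@@H](c2ccc(O[Si](C(C)C)(C(C)C)C(C)C)c(CC=C(C)C)c2)O1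
F7 | step 10 | 5-methylhex-4-en-1-yne | C#CCC=C(C)C
F8 | step 10 | lithium 5-methylhex-4-en-1-ynide | [Li]C#CCC=C(C)C
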